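Ring A (C1–C5, C10) of the purchasable ent-labdane 14-deoxyandrographolide holds its C4 hydroxymethyl on the wrong face, so it is contracted to an A-nor cyclopentane and rebuilt. The key step is a semipinacol ring expansion of the tertiary C3 cyclopentanol carrying a 2-methyloxiranyl group: C5 migrates from C3 to the epoxide carbon C4 with inversion, creating in one operation six-membered ring A and its β-hydroxy ketone motif O=C3–C4–C18–OH, with quaternary C4 bearing the equatorial hydroxymethyl and axial methyl. The epoxy alcohol comes from Wagner–Meerwein contraction, excision of the old hydroxymethyl carbon, α-hydroxylation, methylenation and hydroxyl-directed epoxidation; the butenolide is transposed through its ene-diol.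

Key step: step 9

Remark (assumption): 14-deoxyandrographolide (1) is taken as a catalogue compound; labdane numbering is used, α = face of the C10 methyl, β = face of H-5 and H-9, "A-nor" = five-membered ring A (C10, C1, C2, C3, C5) with C4 exocyclic on C3; the C4 carbinol centre of 4–6 is left unassigned because it becomes sp2 in step 4.

Step 1
Reactants: 1 14-deoxyandrographolide
Product: 2 19-O-benzoyl-14-deoxyandrographolide
Conditions: BzCl (1.1 equiv), pyridine, CH2Cl2, −20 °C
Reagents that add atoms: benzoyl chloride, O=C(Cl)c1ccccc1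
Why: Selective O-acylation, since the primary C4 hydroxymethyl should react well before the secondary C3 hydroxyl next to quaternary C4, and the benzoate is placed as a neighbouring group for step 2.

Step 2
Reactants: 2 19-O-benzoyl-14-deoxyandrographolide
Product: 5 A-nor hydroxy benzoate, via 3-O-triflate 3 (not isolated), via dioxolanylium ion 4 (not isolated)
Conditions: Tf2O, pyridine, CH2Cl2, −40 → 0 °C; then aq. NaHCO3
Reagents that add atoms: water, O
Why: Wagner–Meerwein ring contraction: the equatorial C3 triflate has only the C4–C5 ring bond anti-periplanar (no anti hydrogen for elimination), so C5 should shift from C4 to C3 with inversion at C3 (H-3 β), the tertiary C4 cation should be trapped by the neighbouring benzoate as a 1,3-dioxolan-2-ylium ion, and hydrolysis should give the hydroxy benzoate (an O4-benzoate regioisomer would converge in step 3).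

Step 3
Reactants: 5 A-nor hydroxy benzoate
Product: 6 A-nor tetraol
Conditions: i-Bu2AlH (8 equiv), CH2Cl2, −78 → 0 °C; aq. potassium sodium tartrate
Reagents that add atoms: none
Why: Hydride reduction of both esters: the benzoate is cleaved and the butenolide is reduced through its lactol to the (Z)-2-substituted but-2-ene-1,4-diol, which keeps the cis geometry of the ring.

Step 4
Reactants: 6 A-nor tetraol
Product: 7 A-nor methyl ketone diol
Conditions: NaIO4, THF/H2O, 0 °C → rt
Reagents that add atoms: none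
Why: Glycol cleavage: periodate should cut only the vicinal tertiary/primary diol, excising the old hydroxymethyl carbon as formaldehyde and leaving the 3α-acetyl group, while the 1,4-diol and both alkenes are inert.

Step 5
Reactants: 7 A-nor methyl ketone diol
Product: 8 bis-TBS ether of 7
Conditions: TBSCl, imidazole, DMF, 0 °C → rt
Reagents that add atoms: tert-butyldimethylsilyl chloride, CC(C)(C)[Si](C)(C)Cl
Why: Silyl ether formation on the two primary allylic hydroxyls masks the ene-diol against the enolate, ylide and Lewis-acid steps that follow.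

Step 6
Reactants: 8 bis-TBS methyl ketone
Product: 10 3β-hydroxy-3α-acetyl A-nor compound, via 3β-hydroperoxide 9 (not isolated)
Conditions: t-BuOK, O2, P(OEt)3, THF/t-BuOH, −25 °C
Reagents that add atoms: dioxygen, O=O
Why: Enolate autoxidation (α-hydroxylation): equilibrating t-BuOK should give the more substituted C3 enolate, which should trap O2 on the β face, anti to the C10 methyl that shields the α face of the five-membered ring, and the phosphite reduces the hydroperoxide in situ (the protocol is known for the tertiary α-carbon of 20-oxopregnanes).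

Step 7
Reactants: 10 3β-hydroxy-3α-acetyl A-nor compound
Product: 11 3β-hydroxy-3α-isopropenyl A-nor compound
Conditions: Ph3PCH3Br, KN(SiMe3)2, THF, 0 °C; then 10, −20 °C → rt
Reagents that add atoms: methyltriphenylphosphonium bromide, [Br-].C[P+](c1ccccc1)(c1ccccc1)c1ccccc1
Why: Wittig methylenation of the methyl ketone; excess non-stabilised ylide tolerates the tertiary alkoxide, and the low temperature should keep the α-ketol from an acyloin shift.

Step 8
Reactants: 11 3β-hydroxy-3α-isopropenyl A-nor compound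
Product: 12 epoxy alcohol
Conditions: VO(acac)2 (5 mol %), t-BuOOH, CH2Cl2, 0 °C
Reagents that add atoms: tert-butyl hydroperoxide, CC(C)(C)OO
Why: Hydroxyl-directed vanadium/t-BuOOH epoxidation of the tertiary allylic alcohol only; with the O–C3–C4=C dihedral near 50° the C2 methylene should eclipse the vinylic methyl and the bulkier C5 should lie out of plane, so oxygen is delivered to the face that gives the (4R)-epoxide with C5 anti to the new C4–O bond.

Step 9
Reactants: 12 epoxy alcohol
Product: 13 ring-expanded 18-hydroxy-3-ketone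
Conditions: BF3·OEt2 (0.3 equiv), CH2Cl2, −78 °C; aq. NaHCO3
Reagents that add atoms: none
Why: BF3 coordination ionises the epoxide at its tertiary carbon C4 and, in concert, the C3–C5 ring bond, which lies anti-periplanar to the breaking C4–O bond in the conformer that step 8 also uses, migrates to C4 while the C3 hydroxyl becomes the carbonyl (semipinacol rearrangement of a 2,3-epoxy alcohol, the type known for tertiary α-hydroxy epoxides). No ring is closed by cyclisation; ring A arises by enlargement of the five-membered ring (C10, C1, C2, C3, C5) to the six-membered ring through insertion of C4 between C3 and C5 (1,2-alkyl shift). The only new stereocentre, quaternary C4, is set by inversion at the epoxide carbon, so the epoxide configuration from step 8 puts the hydroxymethyl on the β face (equatorial) and the methyl on the α face (axial), while C5 migrates with retention and keeps the trans ring fusion. The step needs C5 and not C2 to migrate, which the higher migratory aptitude of the more substituted, anti-aligned C5 should secure, and it needs cleavage of the tertiary and not the primary C–O bond, which cation stability secures.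

Step 10
Reactants: 13 ring-expanded 18-hydroxy-3-ketone
Product: 14 18-O-TES Δ2 triethylsilyl enol ether
Conditions: Et3SiOTf (2.5 equiv), Et3N, CH2Cl2, −78 → 0 °C
Reagents that add atoms: triethylsilyl trifluoromethanesulfonate, CC[Si](CC)(CC)OS(=O)(=O)C(F)(F)F
Why: Silylation plus soft enolisation: the primary hydroxyl is capped and the ketone, enolisable only towards C2 because C4 is quaternary, should give the Δ2 silyl enol ether.

Step 11
Reactants: 14 18-O-TES Δ2 triethylsilyl enol ether
Product: 16 2β-triethylsilyloxy 3-ketone, via silyloxy epoxide 15 (not isolated)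
Conditions: dimethyldioxirane, acetone/CH2Cl2, −78 → 0 °C
Reagents that add atoms: dimethyldioxirane, CC1(C)OO1
Why: Rubottom oxidation: the dioxirane should epoxidise the electron-rich enol ether much faster than the two other alkenes and from the β face, opposite the axial methyls on C4 and C10, and 1,4-silyl migration should give the equatorial 2β-silyloxy ketone.

Step 12
Reactants: 16 2β-triethylsilyloxy 3-ketone
Product: 17 3α-alcohol
Conditions: NaBH4, MeOH/THF, −20 → 0 °C
Reagents that add atoms: none
Why: Borohydride reduction: axial hydride delivery from the β face, away from the axial C4 methyl, should give the equatorial 3α-alcohol, as for 4,4-disubstituted 3-oxo terpenoids.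

Step 13
Reactants: 17 3α-alcohol; 18 angelic acid
Product: 19 3α-O-angeloyl ester
Conditions: 18, 2,4,6-Cl3C6H2COCl, Et3N, toluene, rt; then 17, DMAP, 70 °C
Reagents that add atoms: none
Why: Yamaguchi esterification through the mixed anhydride, the usual way to acylate a hindered secondary alcohol with angelic acid without Z to E isomerisation; only the C3 hydroxyl is free.

Step 14
Reactants: 19 3α-O-angeloyl ester
Product: 20 angeloyl tetraol
Conditions: HF·pyridine, pyridine, THF, 0 °C → rt
Reagents that add atoms: none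
Why: Fluoride desilylation under buffered acidic conditions should remove all four silyl ethers without acyl migration or ester cleavage.

Step 15
Reactants: 20 angeloyl tetraol
Product: 23 target CNP0335424.2, via hydroxy enal 21 (not isolated), via lactol 22 (not isolated)
Conditions: MnO2, CH2Cl2, rt
Reagents that add atoms: none
Why: Chemoselective allylic oxidation and oxidative lactonisation: MnO2 should oxidise the less hindered allylic alcohol (C15, on the CH= carbon C14) first, the (Z)-hydroxy enal closes to the lactol and this is oxidised to the β-substituted butenolide, while the saturated C2 and C18 hydroxyls are untouched.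

Compound list
1 | 14-deoxyandrographolide: ent-labdane with 8(17)-exocyclic methylene, 3α-OH (equatorial), C4 carrying α (axial) CH2OH and β CH3, H-5β, H-9β, 10α-CH3, C9 side chain CH2CH2 attached to the α-carbon (C13) of a but-2-en-4-olide | C=C1CC[C@H]2[C@@](C)(CC[C@@H](O)[C@@]2(C)CO)[C@@H]1CCC1=CCOC1=O | starting material
2 | 19-O-benzoyl-14-deoxyandrographolide (benzoate on the C4 hydroxymethyl, 3α-OH free) | C=C1CC[C@H]2[C@@](C)(CC[C@@H](O)[C@@]2(C)COC(=O)c3ccccc3)[C@@H]1CCC1=CCOC1=O | intermediate
3 | 3-O-triflate of 2 | C=C1CC[C@H]2[C@@](C)(CC[C@@H](OS(=O)(=O)C(F)(F)F)[C@@]2(C)COC(=O)c3ccccc3)[C@@H]1CCC1=CCOC1=O | intermediate (not isolated)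
4 | A-nor 2-phenyl-1,3-dioxolan-2-ylium triflate: H-3β, the 3α substituent is the 4-methyl-1,3-dioxolan-2-ylium-4-yl carbon C4 (C4 unassigned) | C=C1CC[C@H]2[C@@](C)(CC[C@H]2C3(C)COC(c4ccccc4)=[O+]3)[C@@H]1CCC1=CCOC1=O.[O-]S(=O)(=O)C(F)(F)F | intermediate (not isolated)
5 | A-nor hydroxy benzoate: trans-hydrindane, H-3β, 3α-[1-(benzoyloxy)-2-hydroxypropan-2-yl] (C4 unassigned), butenolide unchanged | C=C1CC[C@H]2[C@@](C)(CC[C@H]2C(C)(O)COC(=O)c3ccccc3)[C@@H]1CCC1=CCOC1=O | intermediate
6 | A-nor tetraol: 3α-(1,2-dihydroxypropan-2-yl) (C4 unassigned); side chain (Z)-CH2CH2C(CH2OH)=CHCH2OH | C=C1CC[C@H]2[C@@](C)(CC[C@H]2C(C)(O)CO)[C@@H]1CC/C(CO)=C/CO | intermediate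
7 | A-nor methyl ketone diol: 3α-acetyl, H-3β, (Z)-ene-1,4-diol side chain | C=C1CC[C@H]2[C@@](C)(CC[C@H]2C(C)=O)[C@@H]1CC/C(CO)=C/CO | intermediate
8 | bis-TBS ether of 7 (O15, O16) | C=C1CC[C@H]2[C@@](C)(CC[C@H]2C(C)=O)[C@@H]1CC/C(CO[Si](C)(C)C(C)(C)C)=C/CO[Si](C)(C)C(C)(C)C | intermediate
9 | 3β-hydroperoxy-3α-acetyl A-nor compound | C=C1CC[C@H]2[C@@](C)(CC[C@@]2(OO)C(C)=O)[C@@H]1CC/C(CO[Si](C)(C)C(C)(C)C)=C/CO[Si](C)(C)C(C)(C)C | intermediate (not isolated)
10 | 3β-hydroxy-3α-acetyl A-nor compound (tertiary α-ketol) | C=C1CC[C@H]2[C@@](C)(CC[C@@]2(O)C(C)=O)[C@@H]1CC/C(CO[Si](C)(C)C(C)(C)C)=C/CO[Si](C)(C)C(C)(C)C | intermediate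
11 | 3β-hydroxy-3α-isopropenyl A-nor compound (tertiary allylic alcohol) | C=C1CC[C@H]2[C@@](C)(CC[C@@]2(O)C(C)=C)[C@@H]1CC/C(CO[Si](C)(C)C(C)(C)C)=C/CO[Si](C)(C)C(C)(C)C | intermediate
12 | epoxy alcohol: 3β-hydroxy-3α-[(2R)-2-methyloxiran-2-yl] A-nor compound | C=C1CC[C@H]2[C@@](C)(CC[C@@]2(O)[C@@]3(C)CO3)[C@@H]1CC/C(CO[Si](C)(C)C(C)(C)C)=C/CO[Si](C)(C)C(C)(C)C | intermediate
13 | ring-expanded hydroxy ketone: trans-decalin, 3-oxo, C4 with α (axial) CH3 and β (equatorial) CH2OH, bis-TBS ene-diol side chain | C=C1CC[C@H]2[C@@](C)(CCC(=O)[C@]2(C)CO)[C@@H]1CC/C(CO[Si](C)(C)C(C)(C)C)=C/CO[Si](C)(C)C(C)(C)C | intermediate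
14 | 18-O-TES ether and Δ2 (C2=C3) triethylsilyl enol ether of 13 | C=C1CC[C@H]2[C@@](C)(CC=C(O[Si](CC)(CC)CC)[C@]2(C)CO[Si](CC)(CC)CC)[C@@H]1CC/C(CO[Si](C)(C)C(C)(C)C)=C/CO[Si](C)(C)C(C)(C)C | intermediate
15 | 2β,3β-epoxy-3α-(triethylsilyloxy) compound | C=C1CC[C@H]2[C@@](C)(C[C@@H]3O[C@]3(O[Si](CC)(CC)CC)[C@]2(C)CO[Si](CC)(CC)CC)[C@@H]1CC/C(CO[Si](C)(C)C(C)(C)C)=C/CO[Si](C)(C)C(C)(C)C | intermediate (not isolated)
16 | 2β-(triethylsilyloxy)-3-ketone (2-OTES equatorial), 18-OTES | C=C1CC[C@H]2[C@@](C)(C[C@H](O[Si](CC)(CC)CC)C(=O)[C@]2(C)CO[Si](CC)(CC)CC)[C@@H]1CC/C(CO[Si](C)(C)C(C)(C)C)=C/CO[Si](C)(C)C(C)(C)C | intermediate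
17 | 3α-alcohol: 2β-OTES, 3α-OH (equatorial), 18-OTES | C=C1CC[C@H]2[C@@](C)(C[C@H](O[Si](CC)(CC)CC)[C@@H](O)[C@]2(C)CO[Si](CC)(CC)CC)[C@@H]1CC/C(CO[Si](C)(C)C(C)(C)C)=C/CO[Si](C)(C)C(C)(C)C | intermediate
18 | angelic acid, (Z)-2-methylbut-2-enoic acid | C/C=C(/C)C(=O)O | starting material
19 | 3α-O-angeloyl ester of 17 | C=C1CC[C@H]2[C@@](C)(C[C@H](O[Si](CC)(CC)CC)[C@@H](OC(=O)/C(C)=C\C)[C@]2(C)CO[Si](CC)(CC)CC)[C@@H]1CC/C(CO[Si](C)(C)C(C)(C)C)=C/CO[Si](C)(C)C(C)(C)C | intermediate
20 | angeloyl tetraol: 2β-OH, 3α-O-angeloyl, 18-OH, (Z)-ene-1,4-diol side chain | C=C1CC[C@H]2[C@@](C)(C[C@H](O)[C@@H](OC(=O)/C(C)=C\C)[C@]2(C)CO)[C@@H]1CC/C(CO)=C/CO | intermediate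
21 | (Z)-hydroxy enal: C15 aldehyde, C16 hydroxyl | C=C1CC[C@H]2[C@@](C)(C[C@H](O)[C@@H](OC(=O)/C(C)=C\C)[C@]2(C)CO)[C@@H]1CC/C(CO)=C/C=O | intermediate (not isolated)
22 | lactol: 5-hydroxy-2,5-dihydrofuran-3-yl side chain (C15 epimers) | C=C1CC[C@H]2[C@@](C)(C[C@H](O)[C@@H](OC(=O)/C(C)=C\C)[C@]2(C)CO)[C@@H]1CCC1=CC(O)OC1 | intermediate (not isolated)
23 | CNP0335424.2: (2S,3S,4S,5S,9R,10S) in labdane numbering; 2β-OH, 3α-O-angeloyl, C4 with α (axial) CH3 and β (equatorial) CH2OH, 8(17)-methylene, β-substituted butenolide | C=C1CC[C@H]2[C@@](C)(C[C@H](O)[C@@H](OC(=O)/C(C)=C\C)[C@]2(C)CO)[C@@H]1CCC1=CC(=O)OC1 | target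

Total step count: 15. Longest linear sequence: 15 steps (1 → 23; angelic acid 18 is used as bought).

Steps most likely to fail

Step 2. The rearranged C4 cation may lose a proton faster than it is captured by the ester, giving alkene mixtures, or the triflate may not ionise cleanly. The fallback sets out from 1 and comes back at 8; it ends the cation by a hydride shift and removes the extra carbon oxidatively. Silylation of the primary hydroxyl (TBSCl, imidazole) gives 19-O-TBS-14-deoxyandrographolide F1. Tf2O with 2,6-di-tert-butyl-4-methylpyridine should trigger the same shift of C5, now ended by a 1,2-hydride shift from the silyloxymethyl carbon (semipinacol), to give the A-nor 2-substituted propanal F2. Deformylative oxygenation of its piperidine enamine (CuCl, O2) should give the A-nor methyl ketone that still carries the butenolide F3. i-Bu2AlH reduces ketone and lactone to the A-nor triol F4, TBSCl silylates the two allylic primary hydroxyls to give the bis-TBS secondary alcohol F5, and Dess–Martin periodinane gives 8.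

Step 8. Poor facial selectivity in the directed epoxidation would give C4 epimers, which the key step carries into 13. The fallback sets out from 10 and comes back at 13; it moves the C4 stereocontrol to an aldol while ring A is still made by ring expansion. NaBH4 reduces 10 to the vicinal diol F6, and MsCl/Et3N sulfonylates the secondary hydroxyl to give the β-mesyloxy alcohol F7. Et3Al should promote the pinacol-type 1,2-shift of C5, giving the ring-expanded 4-methyl-3-ketone F8 (C4 epimerisable). Me3SiCl/NaI/Et3N gives the more substituted Δ3 trimethylsilyl enol ether F9, and hydroxymethylation with aqueous formaldehyde and Yb(OTf)3 from the β face, anti to the axial C10 methyl, should give 13.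

Step 13. Acylation of the hindered C3 hydroxyl may be too slow, or the angeloyl unit may isomerise to the E (tigloyl) isomer during activation. The fallback sets out from 17 and comes back at 19; it builds the Z-alkene after the acylation. Esterification with 2-[bis(2,2,2-trifluoroethoxy)phosphoryl]propanoic acid (carbodiimide, DMAP) gives the phosphonate ester F10, and Still–Gennari olefination with acetaldehyde (KN(SiMe3)2, 18-crown-6, −78 °C) should give 19.

Further compounds
F1 | step 2 | 19-O-TBS-14-deoxyandrographolide | C=C1CC[C@H]2[C@@](C)(CC[C@@H](O)[C@@]2(C)CO[Si](C)(C)C(C)(C)C)[C@@H]1CCC1=CCOC1=O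
F2 | step 2 | A-nor 2-substituted propanal (3α-(1-oxopropan-2-yl), C4 epimers) | C=C1CC[C@H]2[C@@](C)(CC[C@H]2C(C)C=O)[C@@H]1CCC1=CCOC1=O
F3 | step 2 | A-nor methyl ketone with intact butenolide | C=C1CC[C@H]2[C@@](C)(CC[C@H]2C(C)=O)[C@@H]1CCC1=CCOC1=O
F4 | step 2 | A-nor triol (3α-(1-hydroxyethyl), ene-1,4-diol) | C=C1CC[C@H]2[C@@](C)(CC[C@H]2C(C)O)[C@@H]1CC/C(CO)=C/CO
F5 | step 2 | bis-TBS secondary alcohol | C=C1CC[C@H]2[C@@](C)(CC[C@H]2C(C)O)[C@@H]1CC/C(CO[Si](C)(C)C(C)(C)C)=C/CO[Si](C)(C)C(C)(C)C
F6 | step 8 | vicinal diol (3β-hydroxy-3α-(1-hydroxyethyl)) | C=C1CC[C@H]2[C@@](C)(CC[C@@]2(O)C(C)O)[C@@H]1CC/C(CO[Si](C)(C)C(C)(C)C)=C/CO[Si](C)(C)C(C)(C)C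
F7 | step 8 | β-mesyloxy alcohol | C=C1CC[C@H]2[C@@](C)(CC[C@@]2(O)C(C)OS(C)(=O)=O)[C@@H]1CC/C(CO[Si](C)(C)C(C)(C)C)=C/CO[Si](C)(C)C(C)(C)C
F8 | step 8 | ring-expanded 4-methyl-3-ketone | C=C1CC[C@H]2[C@@](C)(CCC(=O)C2C)[C@@H]1CC/C(CO[Si](C)(C)C(C)(C)C)=C/CO[Si](C)(C)C(C)(C)C
F9 | step 8 | Δ3 trimethylsilyl enol ether | C=C1CC[C@H]2[C@@](C)(CCC(O[Si](C)(C)C)=C2C)[C@@H]1CC/C(CO[Si](C)(C)C(C)(C)C)=C/CO[Si](C)(C)C(C)(C)C
F10 | step 13 | 3α-O-[2-(bis(2,2,2-trifluoroethoxy)phosphoryl)propanoyl] ester of 17 | C=C1CC[C@H]2[C@@](C)(C[C@H](O[Si](CC)(CC)CC)[C@@H](OC(=O)C(C)P(=O)(OCC(F)(F)F)OCC(F)(F)F)[C@]2(C)CO[Si](CC)(CC)CC)[C@@H]1CC/C(CO[Si](C)(C)C(C)(C)C)=C/CO[Si](C)(C)C(C)(C)C
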